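## Structural features

The target is a 6,6-disubstituted 4-methoxycyclohex-2-enone. In the numbering used throughout, C6 is the ring carbonyl, C1 the quaternary carbon next to it, C2 a methylene, C3 the methoxy-bearing carbon and C4=C5 the enone double bond. C1 carries an allyl group and a two-carbon side chain: C8 (with a methyl group) and C7 (benzylic, with the acetate and a 3,4,5-trimethoxyphenyl ring). There are four stereocentres: C7 (S) and C8 (S) are neighbours in the anti relationship of a crotylation product, C8 is bonded directly to quaternary C1 (R), and C3 (R) stands 1,3 to C1 with its methoxy group cis to the C8 branch. The fragile groups are the γ-methoxy enone (loss of methanol under acid, deconjugation under base), the benzylic acetate on an electron-rich ring, the terminal alkene, and the C7 oxygen, which is β to C8 and is expelled whenever C8 becomes part of an enolate. The real difficulty is C1: a fully substituted carbon flanked by a carbonyl group, a branched stereogenic carbon and two methylene arms, whose absolute configuration must be tied to three other centres. The key step uses the fact that the C6 ketone is bonded directly to C1 and that the allyl CH2 on C1 can be read as the α-carbon of an acetic ester: C1 is then the β-carbon of an enoate and C6 an acyl anion, so forming C1–C6 closes the carbocycle through C2–C5. Because C1 has no hydrogen, the C6 ketone can enolise only toward C5, which makes the later introduction of the C4=C5 double bond unambiguous.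

## Logic of the disconnections

**23 ⇒ 22 ⇒ 21.** The acetyl C–O bond at C7 and, before it, the O–Si bond are cut last. An acetate would not survive hydride, ylide or amide bases, whereas the silyl ether does; the gain is that one robust group is carried from 5 to 21. The forward steps must remove silicon and acylate without disturbing the γ-methoxy enone.

**21 ⇒ 20 ⇒ 19.** The C4=C5 double bond is removed. The enone is the most sensitive unit and is therefore introduced after all basic and reductive steps; the gain is the plain ketone 19, whose only enolisable position is C5. The forward dehydrogenation must tolerate the allyl group.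

**19 ⇒ 18 ⇒ 17 ⇒ 16.** The terminal C=C bond of the allyl group is cut back to the aldehyde carbon of 18, and the oxidation levels are traced through 17 to the keto ester 16. This turns the allyl CH2 into the α-carbon of an ester and exposes the 1,4-dicarbonyl pattern C6(=O)–C1–CH2–CO2Et. The forward sequence demands methylenation of an aldehyde beside a ketone, and an oxidation of 17 that does not stop at a lactone.

**16 ⇒ 15 (key disconnection).** The C1–C6 bond is cut. It is the one ring bond that joins the ketone carbon to the quaternary centre, and cutting it removes the ring and the quaternary stereocentre together: 15 is an open chain with three stereocentres and one trisubstituted alkene. The forward step must deliver an acyl anion from C6 to one face of a hindered β,β-disubstituted enoate in a 6-exo closure, without base-induced damage.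

**15 ⇒ 13.** The C6 aldehyde is traced to a terminal alkene. The aldehyde is then unveiled directly before the key step and no protected alcohol is needed at C6. The forward cleavage must distinguish a monosubstituted alkene from the enoate and the electron-rich arene.

**13 ⇒ 11 + 12.** The C1=C double bond of the enoate is cut by carbonyl olefination. This detaches the two-carbon ester unit and leaves a ketone that already holds C7, C8 and C3. The forward step must reach a hindered ketone, give the (E)-isomer, and not eliminate either β-oxygen substituent.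

**11 ⇒ 10 ⇒ 6 + 7.** The O–CH3 bond and then the C2–C3 bond are cut (aldol). The cut lies next to the carbonyl group, divides the chain into two pieces of similar size and creates C3 in the step that joins them. It demands reagent-controlled face selectivity, because the resident centres do not favour the required C3 configuration, and a base-free methylation that avoids retro-aldol cleavage.

**6 ⇒ 5 ⇒ 4 ⇒ 1 + 2.** The ketone oxygen is traced to the vinyl group of 5, the silyl group is removed, and the C7–C8 bond is cut (crotylation). Both side-chain stereocentres then come from two achiral commercial compounds in one catalytic step. The demands are anti diastereoselection, Si-face enantioselection, and Markovnikov regiochemistry in the oxidation.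

## Other disconnections considered

**Alternative 1:** The cut removes the C1–C8 bond and the bond between C7 and the C6 oxygen. This leads to the quinone monoketal A2 (2-allyl-4,4,5-trimethoxycyclohexa-2,5-dienone) and (E)-isoelemicin A3.
- Forward step: BF3·OEt2 or a sulfonic acid would ionise A2. The oxocarbenium ion would be attacked at its allyl-bearing carbon by the alkene carbon of A3 that becomes C8, and the benzylic cation at C7 would be trapped by the carbonyl oxygen. The product would be the dihydrobenzofuranone A1.
- In favour: two simple achiral partners; the quaternary carbon and three contiguous centres arise in one operation; the trans aryl/methyl relationship follows from the alkene geometry.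
- Against: A1 would form as a racemate, since a stepwise cationic process offers no evident handle for absolute control. Attack at the unsubstituted α-carbon and bicyclic (5+2) adducts are plausible competitors. A1 also has the ring in the wrong oxidation pattern (carbonyl at C4, C2=C3 enol ether, C6 locked as an enol ether). C3 would have to be set afterwards by conjugate reduction and protonation, and the C4 oxygen removed by 1,2-reduction and acid-induced transposition, on a system prone to lose methanol.
- Comparison: on convergence and step count the alternative is better, at roughly half the length. On relative control of C1, C8 and C7 it is at least equal, because one event sets what the chosen plan sets in three steps. On absolute configuration and on C3 the chosen plan is stronger, because each centre is placed by a catalyst or reagent; this decides the matter for a single enantiomer.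

**Alternative 2:** The cut removes C1–C6 and C2–C3, giving 3-hydroxy-2-pyrone A5 and the α-substituted acrolein A6, which carries C8 and C7.
- Forward step: triethylamine or a cinchona-derived amine would deprotonate A5, and the electron-rich diene would add to A6 to give the bicyclic lactone A4.
- In favour: C1, both ring oxygens (C3 and C6) and the C4=C5 double bond would arrive together. The C3 configuration would be tied to C1 by the bicyclic framework, and catalytic asymmetric versions of this cycloaddition exist.
- Against: A6 is an α-branched acrolein with a bulky stereogenic substituent, a poor dienophile for which catalyst and substrate preferences may be mismatched. A4 could lose carbon dioxide on warming. The lactone bridge must be excised (the extra carboxyl carbon removed to reveal the C6 ketone, the C3 oxygen freed and methylated). The formyl group must be lengthened by two carbons to the allyl group.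
- Comparison: it is better in that no late dehydrogenation is needed and C3 is not set by a separate, moderately selective aldol reaction. Step count is about equal. The chosen plan is simpler in that the ester arm needs only reduction and methylenation, whereas A4 needs a carbon excised and a two-carbon homologation. Mechanistically both key steps are base-triggered and mild; the cycloaddition builds two bonds, the Stetter closure one.

**Alternative 3:** The cut removes the C3–C4 bond. The precursor A8 is an acyclic (Z)-β-iodoenone whose C1 bears two identical 2-oxoethyl arms.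
- Forward step: CrCl2 with catalytic NiCl2 would generate a vinylchromium species at C4 that adds to one of the two diastereotopic aldehyde arms, giving the hydroxy enone A7.
- In favour: the enone and the C7 acetate would pass through unchanged, so only O-methylation and methylenation remain after ring closure. The organochromium addition tolerates esters, ketones and the second aldehyde.
- Against: C1 and C3 would both be set by group and face selection under control of the remote C8 and C7 centres across a quaternary carbon, for which no reliable model exists, so up to four diastereomers are possible. A8 combines an isomerisable iodoenone with two enolisable aldehydes and would be long to assemble.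
- Comparison: the end game is clearly better, two steps against seven. The mechanism is equally well understood. The chosen plan is preferred because its quaternary centre is set by a chiral catalyst and not by an untested diastereotopic group selection, and because its precursor is reached in seven linear steps.

Key step: step 8

Assumption: the senses of induction of (S)-TRIP in step 1 (Si-face crotyl transfer), (−)-Ipc2BCl in step 4 (Re-face aldol addition) and the (5aR,10bS) triazolium salt in step 8 (Re-face attack at the enoate β-carbon) are assigned by analogy with simple model substrates; each is available in both mirror-image forms, and the antipode is to be used wherever the analogy does not hold.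

## Route

Step 1
Reactants: 1 3,4,5-trimethoxybenzaldehyde; 2 (E)-crotylboronic acid pinacol ester
Product: 4 (1S,2S)-2-methyl-1-(3,4,5-trimethoxyphenyl)but-3-en-1-ol, via pinacol borate ester 3 (not isolated)
Conditions: (S)-TRIP [(S)-3,3'-bis(2,4,6-triisopropylphenyl)-1,1'-binaphthyl-2,2'-diyl hydrogen phosphate] (5 mol %), toluene, −30 °C; aqueous NaHCO3 work-up
Reagents that add atoms: none
Why: Chiral phosphoric acid-catalysed crotylboration through a closed chair transition state, in which the (E)-crotyl geometry becomes the anti C7/C8 relationship; the acid, hydrogen-bonded to a boronate oxygen, should direct the crotyl group to the Si face of the aldehyde and so set 7S and 8S together.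

Step 2
Reactants: 4 (1S,2S)-2-methyl-1-(3,4,5-trimethoxyphenyl)but-3-en-1-ol
Product: 5 tert-butyldimethyl{[(1S,2S)-2-methyl-1-(3,4,5-trimethoxyphenyl)but-3-en-1-yl]oxy}silane
Conditions: TBSOTf, 2,6-lutidine, CH2Cl2, 0 °C
Reagents that add atoms: tert-butyldimethylsilyl trifluoromethanesulfonate, CC(C)(C)[Si](C)(C)OS(=O)(=O)C(F)(F)F
Why: O-silylation of a hindered secondary benzylic alcohol with the silyl triflate and a non-nucleophilic base; no stereocentre is touched.

Step 3
Reactants: 5 tert-butyldimethyl{[(1S,2S)-2-methyl-1-(3,4,5-trimethoxyphenyl)but-3-en-1-yl]oxy}silane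
Product: 6 (3R,4S)-4-[(tert-butyldimethylsilyl)oxy]-3-methyl-4-(3,4,5-trimethoxyphenyl)butan-2-one
Conditions: PdCl2 (10 mol %), CuCl (50 mol %), O2 (1 atm), DMF/H2O 7:1, rt
Reagents that add atoms: water, O
Why: Tsuji–Wacker oxidation of a monosubstituted alkene; Markovnikov hydroxypalladation should give the methyl ketone, and the nearly neutral medium should leave the silyl ether and the α-stereocentre intact (the change of the C8 descriptor from S to R is a priority change only).

Step 4
Reactants: 6 (3R,4S)-4-[(tert-butyldimethylsilyl)oxy]-3-methyl-4-(3,4,5-trimethoxyphenyl)butan-2-one; 7 pent-4-enal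
Product: 10 (1S,2R,5S)-1-[(tert-butyldimethylsilyl)oxy]-5-hydroxy-2-methyl-1-(3,4,5-trimethoxyphenyl)non-8-en-3-one, via boron enolate 8 (not isolated), via boron aldolate 9 (not isolated)
Conditions: (−)-Ipc2BCl, Et3N, Et2O, 0 °C; then 7, −78 → −20 °C; then MeOH, pH 7 buffer, 30% H2O2, 0 °C
Reagents that add atoms: none
Why: Diisopinocampheylboron-mediated aldol reaction of a methyl ketone: enolisation occurs on the methyl side, and the isopinocampheyl ligands should direct addition to the Re face of the aldehyde, giving the 5S carbinol (1,4-anti to the C8 methyl group). The resident α-methyl centre is expected to oppose this weakly, so a separable minor epimer is anticipated.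

Step 5
Reactants: 10 (1S,2R,5S)-1-[(tert-butyldimethylsilyl)oxy]-5-hydroxy-2-methyl-1-(3,4,5-trimethoxyphenyl)non-8-en-3-one
Product: 11 (1S,2R,5S)-1-[(tert-butyldimethylsilyl)oxy]-5-methoxy-2-methyl-1-(3,4,5-trimethoxyphenyl)non-8-en-3-one
Conditions: Me3OBF4, 1,8-bis(dimethylamino)naphthalene, CH2Cl2, 0 °C → rt
Reagents that add atoms: trimethyloxonium tetrafluoroborate, C[O+](C)C.F[B-](F)(F)F
Why: O-methylation with an oxonium salt and a hindered amine base; no alkoxide is formed, so retro-aldol cleavage and β-elimination of the β-hydroxy ketone should be avoided.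

Step 6
Reactants: 11 (1S,2R,5S)-1-[(tert-butyldimethylsilyl)oxy]-5-methoxy-2-methyl-1-(3,4,5-trimethoxyphenyl)non-8-en-3-one; 12 triethyl phosphonoacetate
Product: 13 ethyl (2E,5S)-3-{(1S,2S)-1-[(tert-butyldimethylsilyl)oxy]-1-(3,4,5-trimethoxyphenyl)propan-2-yl}-5-methoxynona-2,8-dienoate
Conditions: NaH, THF, 0 °C; then 11, 0 → 60 °C; chromatographic removal of the (Z)-isomer
Reagents that add atoms: none
Why: Horner–Wadsworth–Emmons olefination of a ketone; the stabilised phosphonate anion is a weak base relative to the ketone α-hydrogens, and reversible addition should favour the (E)-isomer, in which the ester is trans to the branched C8 substituent and cis to the methylene arm. Only the pure (E)-isomer is carried on, because the face selectivity of step 8 depends on the alkene geometry.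

Step 7
Reactants: 13 ethyl (2E,5S)-3-{(1S,2S)-1-[(tert-butyldimethylsilyl)oxy]-1-(3,4,5-trimethoxyphenyl)propan-2-yl}-5-methoxynona-2,8-dienoate
Product: 15 ethyl (2E,5S)-3-{(1S,2S)-1-[(tert-butyldimethylsilyl)oxy]-1-(3,4,5-trimethoxyphenyl)propan-2-yl}-5-methoxy-8-oxooct-2-enoate, via vicinal diol 14 (not isolated)
Conditions: OsO4 (2 mol %), NaIO4 (4 equiv), 2,6-lutidine, dioxane/H2O 3:1, rt
Reagents that add atoms: osmium tetroxide, O=[Os](=O)(=O)=O; sodium periodate, [Na+].[O-]I(=O)(=O)=O
Why: Lemieux–Johnson cleavage; the electron-rich monosubstituted alkene should be dihydroxylated far faster than the hindered, electron-poor trisubstituted enoate, and the buffered medium should keep the new aldehyde from condensing.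

Step 8
Reactants: 15 ethyl (2E,5S)-3-{(1S,2S)-1-[(tert-butyldimethylsilyl)oxy]-1-(3,4,5-trimethoxyphenyl)propan-2-yl}-5-methoxy-8-oxooct-2-enoate
Product: 16 ethyl 2-[(1S,5S)-1-{(1S,2S)-1-[(tert-butyldimethylsilyl)oxy]-1-(3,4,5-trimethoxyphenyl)propan-2-yl}-5-methoxy-2-oxocyclohexyl]acetate
Conditions: (5aR,10bS)-2-(pentafluorophenyl)-5a,10b-dihydro-4H,6H-indeno[2,1-b][1,2,4]triazolo[4,3-d][1,4]oxazin-2-ium tetrafluoroborate (20 mol %), KN(SiMe3)2 (18 mol %), toluene, 23 °C
Reagents that add atoms: none
Why: Intramolecular Stetter reaction: the triazolylidene freed from the salt by KN(SiMe3)2 adds to the aldehyde (ring C6), proton transfer gives the Breslow intermediate, and this acyl anion equivalent adds to the enoate β-carbon (ring C1); proton transfer to the ester α-carbon and loss of the carbene release ketone 16 and the catalyst. The closest known reaction type is the enantioselective triazolium-catalysed Stetter cyclisation of aldehydes onto β,β-disubstituted unsaturated esters to give ketones with an α-quaternary centre; a six-membered carbocycle from an aliphatic aldehyde lies at the edge of that scope, which is why the electron-poor N-pentafluorophenyl catalyst and a non-coordinating solvent are chosen. The single ring is closed in the 6-exo-trig mode, the two enoate carbons C2 and C1 of 15 staying outside the ring as the CH2CO2Et arm. The new stereocentre (ring C1) is fixed by the face of the enoate that is attacked; the Re face of C3 of 15 is required and is to be imposed by the chiral triazolium catalyst. The substrate is expected to reinforce this, because a chair-like transition state with both the methoxy group and the bulky silyloxy(aryl) branch equatorial leads to the same configuration (branch and methoxy 1,3-cis), and in the (E)-isomer the ester then points away from the branch. Chemoselectivity over benzoin or aldol self-condensation should follow from intramolecularity and from keeping the base below the amount of triazolium salt, which also leaves no free amide base to deprotonate the γ-carbon and expel silyloxide. The new centre carries no hydrogen, so its configuration cannot be lost afterwards.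

Step 9
Reactants: 16 ethyl 2-[(1S,5S)-1-{(1S,2S)-1-[(tert-butyldimethylsilyl)oxy]-1-(3,4,5-trimethoxyphenyl)propan-2-yl}-5-methoxy-2-oxocyclohexyl]acetate
Product: 17 2-[(1R,5S)-1-{(1S,2S)-1-[(tert-butyldimethylsilyl)oxy]-1-(3,4,5-trimethoxyphenyl)propan-2-yl}-2-hydroxy-5-methoxycyclohexyl]ethan-1-ol (both epimers at the ring carbinol carbon)
Conditions: LiAlH4, THF, 0 °C; aqueous NaOH work-up
Reagents that add atoms: none
Why: Hydride reduction of ester and ketone together; the silyl and methyl ethers are inert, and the mixture at the new carbinol carbon is of no consequence because that carbon is reoxidised in step 10.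

Step 10
Reactants: 17 2-[(1R,5S)-1-{(1S,2S)-1-[(tert-butyldimethylsilyl)oxy]-1-(3,4,5-trimethoxyphenyl)propan-2-yl}-2-hydroxy-5-methoxycyclohexyl]ethan-1-ol
Product: 18 2-[(1S,5S)-1-{(1S,2S)-1-[(tert-butyldimethylsilyl)oxy]-1-(3,4,5-trimethoxyphenyl)propan-2-yl}-5-methoxy-2-oxocyclohexyl]acetaldehyde
Conditions: (COCl)2, DMSO, CH2Cl2, −78 °C; then Et3N, −78 → 0 °C
Reagents that add atoms: none
Why: Double Swern oxidation: both hydroxyl groups are converted into alkoxysulfonium ions before the base is added, so the hydroxy aldehyde that would close to a lactol and be oxidised on to a lactone is never present.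

Step 11
Reactants: 18 2-[(1S,5S)-1-{(1S,2S)-1-[(tert-butyldimethylsilyl)oxy]-1-(3,4,5-trimethoxyphenyl)propan-2-yl}-5-methoxy-2-oxocyclohexyl]acetaldehyde
Product: 19 (2R,4S)-2-allyl-2-{(1S,2S)-1-[(tert-butyldimethylsilyl)oxy]-1-(3,4,5-trimethoxyphenyl)propan-2-yl}-4-methoxycyclohexan-1-one
Conditions: Ph3PCH3Br, KN(SiMe3)2, THF, 0 °C; then 18, −78 → 0 °C
Reagents that add atoms: methyltriphenylphosphonium bromide, C[P+](c1ccccc1)(c1ccccc1)c1ccccc1.[Br-]
Why: Wittig methylenation; the unhindered aldehyde should react at low temperature, while the ketone, which is attached to a quaternary carbon, is left alone when only a slight excess of ylide is used.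

Step 12
Reactants: 19 (2R,4S)-2-allyl-2-{(1S,2S)-1-[(tert-butyldimethylsilyl)oxy]-1-(3,4,5-trimethoxyphenyl)propan-2-yl}-4-methoxycyclohexan-1-one
Product: 20 {[(4S,6R)-6-allyl-6-{(1S,2S)-1-[(tert-butyldimethylsilyl)oxy]-1-(3,4,5-trimethoxyphenyl)propan-2-yl}-4-methoxycyclohex-1-en-1-yl]oxy}trimethylsilane
Conditions: TMSOTf, Et3N, CH2Cl2, 0 °C; non-acidic work-up, used without chromatography
Reagents that add atoms: trimethylsilyl trifluoromethanesulfonate, C[Si](C)(C)OS(=O)(=O)C(F)(F)F
Why: Soft enolisation to the silyl enol ether; the regiochemistry is fixed because the only α-hydrogens lie on C5, the other α-carbon being quaternary.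

Step 13
Reactants: 20 {[(4S,6R)-6-allyl-6-{(1S,2S)-1-[(tert-butyldimethylsilyl)oxy]-1-(3,4,5-trimethoxyphenyl)propan-2-yl}-4-methoxycyclohex-1-en-1-yl]oxy}trimethylsilane
Product: 21 (4R,6R)-6-allyl-6-{(1S,2S)-1-[(tert-butyldimethylsilyl)oxy]-1-(3,4,5-trimethoxyphenyl)propan-2-yl}-4-methoxycyclohex-2-en-1-one
Conditions: Pd(OAc)2 (1.1 equiv), MeCN, rt
Reagents that add atoms: none
Why: Saegusa–Ito oxidation: the enol ether transfers C5 to divalent palladium, and β-hydride elimination from C4 gives the enone; the methoxy group is γ to the metal and cannot be eliminated, and the C3 stereocentre is untouched (its descriptor changes from S to R by priority only).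

Step 14
Reactants: 21 (4R,6R)-6-allyl-6-{(1S,2S)-1-[(tert-butyldimethylsilyl)oxy]-1-(3,4,5-trimethoxyphenyl)propan-2-yl}-4-methoxycyclohex-2-en-1-one
Product: 22 (4R,6R)-6-allyl-6-[(1S,2S)-1-hydroxy-1-(3,4,5-trimethoxyphenyl)propan-2-yl]-4-methoxycyclohex-2-en-1-one
Conditions: HF·pyridine, pyridine, THF, 0 °C → rt
Reagents that add atoms: none
Why: Fluoride-mediated cleavage of the Si–O bond in a pyridine-buffered medium, which is neither basic enough to deconjugate the γ-methoxy enone nor acidic enough to ionise the allylic ether or the benzylic alcohol.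

Step 15
Reactants: 22 (4R,6R)-6-allyl-6-[(1S,2S)-1-hydroxy-1-(3,4,5-trimethoxyphenyl)propan-2-yl]-4-methoxycyclohex-2-en-1-one
Product: 23 (1S,2S)-2-[(1R,5R)-1-allyl-5-methoxy-2-oxocyclohex-3-en-1-yl]-1-(3,4,5-trimethoxyphenyl)propyl acetate
Conditions: Ac2O, pyridine, DMAP (10 mol %), CH2Cl2, 0 °C → rt
Reagents that add atoms: acetic anhydride, CC(=O)OC(C)=O
Why: DMAP-catalysed acylation of the secondary benzylic alcohol with retention at C7; the conditions are mild enough for the enone and the allylic ether.

## Compound list

1 | 3,4,5-trimethoxybenzaldehyde | COc1cc(C=O)cc(OC)c1OC | starting material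
2 | (E)-crotylboronic acid pinacol ester | C/C=C/CB1OC(C)(C)C(C)(C)O1 | starting material
3 | 4,4,5,5-tetramethyl-2-{[(1S,2S)-2-methyl-1-(3,4,5-trimethoxyphenyl)but-3-en-1-yl]oxy}-1,3,2-dioxaborolane | C=C[C@H](C)[C@H](OB1OC(C)(C)C(C)(C)O1)c1cc(OC)c(OC)c(OC)c1 | intermediate (not isolated)
4 | (1S,2S)-2-methyl-1-(3,4,5-trimethoxyphenyl)but-3-en-1-ol | C=C[C@H](C)[C@H](O)c1cc(OC)c(OC)c(OC)c1 | intermediate
5 | tert-butyldimethyl{[(1S,2S)-2-methyl-1-(3,4,5-trimethoxyphenyl)but-3-en-1-yl]oxy}silane | C=C[C@H](C)[C@H](O[Si](C)(C)C(C)(C)C)c1cc(OC)c(OC)c(OC)c1 | intermediate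
6 | (3R,4S)-4-[(tert-butyldimethylsilyl)oxy]-3-methyl-4-(3,4,5-trimethoxyphenyl)butan-2-one | CC(=O)[C@H](C)[C@H](O[Si](C)(C)C(C)(C)C)c1cc(OC)c(OC)c(OC)c1 | intermediate
7 | pent-4-enal | C=CCCC=O | starting material
8 | bis[(−)-isopinocampheyl]boron enolate of 6 (boron on the enol oxygen, terminal CH2=C) | C=C(OB([C@@H]1C[C@@H]2C[C@H]([C@H]1C)C2(C)C)[C@@H]1C[C@@H]2C[C@H]([C@H]1C)C2(C)C)[C@H](C)[C@H](O[Si](C)(C)C(C)(C)C)c1cc(OC)c(OC)c(OC)c1 | intermediate (not isolated)
9 | bis[(−)-isopinocampheyl]borinate ester of 10 (boron on the C5 oxygen) | O=C(C[C@@H](OB([C@@H]1C[C@@H]2C[C@H]([C@H]1C)C2(C)C)[C@@H]1C[C@@H]2C[C@H]([C@H]1C)C2(C)C)CCC=C)[C@H](C)[C@H](O[Si](C)(C)C(C)(C)C)c1cc(OC)c(OC)c(OC)c1 | intermediate (not isolated)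
10 | (1S,2R,5S)-1-[(tert-butyldimethylsilyl)oxy]-5-hydroxy-2-methyl-1-(3,4,5-trimethoxyphenyl)non-8-en-3-one | O=C(C[C@@H](O)CCC=C)[C@H](C)[C@H](O[Si](C)(C)C(C)(C)C)c1cc(OC)c(OC)c(OC)c1 | intermediate
11 | (1S,2R,5S)-1-[(tert-butyldimethylsilyl)oxy]-5-methoxy-2-methyl-1-(3,4,5-trimethoxyphenyl)non-8-en-3-one | O=C(C[C@@H](OC)CCC=C)[C@H](C)[C@H](O[Si](C)(C)C(C)(C)C)c1cc(OC)c(OC)c(OC)c1 | intermediate
12 | triethyl phosphonoacetate | CCOC(=O)CP(=O)(OCC)OCC | starting material
13 | ethyl (2E,5S)-3-{(1S,2S)-1-[(tert-butyldimethylsilyl)oxy]-1-(3,4,5-trimethoxyphenyl)propan-2-yl}-5-methoxynona-2,8-dienoate | CCOC(=O)/C=C(\C[C@@H](OC)CCC=C)[C@H](C)[C@H](O[Si](C)(C)C(C)(C)C)c1cc(OC)c(OC)c(OC)c1 | intermediate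
14 | ethyl (2E,5S)-3-{(1S,2S)-1-[(tert-butyldimethylsilyl)oxy]-1-(3,4,5-trimethoxyphenyl)propan-2-yl}-8,9-dihydroxy-5-methoxynon-2-enoate (both C8 epimers) | CCOC(=O)/C=C(\C[C@@H](OC)CCC(O)CO)[C@H](C)[C@H](O[Si](C)(C)C(C)(C)C)c1cc(OC)c(OC)c(OC)c1 | intermediate (not isolated)
15 | ethyl (2E,5S)-3-{(1S,2S)-1-[(tert-butyldimethylsilyl)oxy]-1-(3,4,5-trimethoxyphenyl)propan-2-yl}-5-methoxy-8-oxooct-2-enoate | CCOC(=O)/C=C(\C[C@@H](OC)CCC=O)[C@H](C)[C@H](O[Si](C)(C)C(C)(C)C)c1cc(OC)c(OC)c(OC)c1 | intermediate
16 | ethyl 2-[(1S,5S)-1-{(1S,2S)-1-[(tert-butyldimethylsilyl)oxy]-1-(3,4,5-trimethoxyphenyl)propan-2-yl}-5-methoxy-2-oxocyclohexyl]acetate | CCOC(=O)C[C@]1([C@H](C)[C@H](O[Si](C)(C)C(C)(C)C)c2cc(OC)c(OC)c(OC)c2)C[C@@H](OC)CCC1=O | intermediate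
17 | 2-[(1R,5S)-1-{(1S,2S)-1-[(tert-butyldimethylsilyl)oxy]-1-(3,4,5-trimethoxyphenyl)propan-2-yl}-2-hydroxy-5-methoxycyclohexyl]ethan-1-ol (both epimers at the ring carbinol carbon) | OCC[C@]1([C@H](C)[C@H](O[Si](C)(C)C(C)(C)C)c2cc(OC)c(OC)c(OC)c2)C[C@@H](OC)CCC1O | intermediate
18 | 2-[(1S,5S)-1-{(1S,2S)-1-[(tert-butyldimethylsilyl)oxy]-1-(3,4,5-trimethoxyphenyl)propan-2-yl}-5-methoxy-2-oxocyclohexyl]acetaldehyde | O=CC[C@]1([C@H](C)[C@H](O[Si](C)(C)C(C)(C)C)c2cc(OC)c(OC)c(OC)c2)C[C@@H](OC)CCC1=O | intermediate
19 | (2R,4S)-2-allyl-2-{(1S,2S)-1-[(tert-butyldimethylsilyl)oxy]-1-(3,4,5-trimethoxyphenyl)propan-2-yl}-4-methoxycyclohexan-1-one | C=CC[C@]1([C@H](C)[C@H](O[Si](C)(C)C(C)(C)C)c2cc(OC)c(OC)c(OC)c2)C[C@@H](OC)CCC1=O | intermediate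
20 | {[(4S,6R)-6-allyl-6-{(1S,2S)-1-[(tert-butyldimethylsilyl)oxy]-1-(3,4,5-trimethoxyphenyl)propan-2-yl}-4-methoxycyclohex-1-en-1-yl]oxy}trimethylsilane | C=CC[C@]1([C@H](C)[C@H](O[Si](C)(C)C(C)(C)C)c2cc(OC)c(OC)c(OC)c2)C[C@@H](OC)CC=C1O[Si](C)(C)C | intermediate
21 | (4R,6R)-6-allyl-6-{(1S,2S)-1-[(tert-butyldimethylsilyl)oxy]-1-(3,4,5-trimethoxyphenyl)propan-2-yl}-4-methoxycyclohex-2-en-1-one | C=CC[C@]1([C@H](C)[C@H](O[Si](C)(C)C(C)(C)C)c2cc(OC)c(OC)c(OC)c2)C[C@@H](OC)C=CC1=O | intermediate
22 | (4R,6R)-6-allyl-6-[(1S,2S)-1-hydroxy-1-(3,4,5-trimethoxyphenyl)propan-2-yl]-4-methoxycyclohex-2-en-1-one | C=CC[C@]1([C@H](C)[C@H](O)c2cc(OC)c(OC)c(OC)c2)C[C@@H](OC)C=CC1=O | intermediate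
23 | (1S,2S)-2-[(1R,5R)-1-allyl-5-methoxy-2-oxocyclohex-3-en-1-yl]-1-(3,4,5-trimethoxyphenyl)propyl acetate | C=CC[C@]1([C@H](C)[C@H](OC(C)=O)c2cc(OC)c(OC)c(OC)c2)C[C@@H](OC)C=CC1=O | target

## Step count and least certain steps

Total step count: 15. Longest linear sequence: 15 steps, from 1 to 23; compounds 2, 7 and 12 are purchased.

**Step 8 (key step).** The Breslow intermediate may add too slowly to the β-carbon. That carbon becomes fully substituted, carries a branched substituent, and in the (E)-isomer has the ester on the same side as the tether, which differs from the simplest model enoates. Aldehyde self-condensation and catalyst decay could then take over. Loss of face selectivity is also possible if catalyst and substrate preferences disagree.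
Fallback: starting from 15, a ketyl–olefin cyclisation with SmI2 (THF, t-BuOH, −78 → 0 °C) would add the ketyl radical anion of C6 to the enoate β-carbon in a 6-exo closure. The resulting γ-hydroxy ester should lactonise to the γ-lactone 3a-{(1S,2S)-1-[(tert-butyldimethylsilyl)oxy]-1-(3,4,5-trimethoxyphenyl)propan-2-yl}-5-methoxyhexahydro-1-benzofuran-2(3H)-one F1. Reduction of F1 with LiAlH4 returns to the route at 17. The C1 configuration would then rest on substrate control through the same chair preference; the C6 configuration is irrelevant.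

**Step 6.** Addition of the phosphonate anion to the α-branched ketone may be slow. During the delay, enolisation toward C8 or C2 could expel silyloxide or methoxide or epimerise C8, and the E/Z ratio may be modest.
Fallback: starting from 11, lithium ethoxyacetylide (ethoxyacetylene, n-BuLi, THF, −78 °C) should add to the ketone without enolisation to give the tertiary propargylic alcohol 1-ethoxy-3-{(1S,2R)-1-[(tert-butyldimethylsilyl)oxy]-1-(3,4,5-trimethoxyphenyl)propan-2-yl}-5-methoxynon-8-en-1-yn-3-ol F2. A Meyer–Schuster rearrangement (Sc(OTf)3 cat., EtOH/CH2Cl2, rt) then gives the enoate and, after separation of geometric isomers, returns to the route at 13.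

**Step 4.** Face selectivity may be poor: methyl ketone boron enolates respond only moderately to the isopinocampheyl ligands, and the α-methyl centre of 6 has an opposing 1,4-syn preference.
Fallback: starting from 5, the C3 centre is taken from an enantiopure epoxide.
- Cleavage of the alkene (OsO4, NaIO4, 2,6-lutidine) gives (2R,3S)-3-[(tert-butyldimethylsilyl)oxy]-2-methyl-3-(3,4,5-trimethoxyphenyl)propanal F3.
- Propane-1,3-dithiol with MgBr2·OEt2 converts it into the dithiane tert-butyl{[(1S,2R)-2-(1,3-dithian-2-yl)-1-(3,4,5-trimethoxyphenyl)propoxy]}dimethylsilane F4.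
- Lithiation (t-BuLi, THF/HMPA, −78 °C) and opening of (S)-2-(but-3-en-1-yl)oxirane (C=CCC[C@H]1CO1) at its terminal carbon gives (2S)-1-(2-{(1S,2R)-1-[(tert-butyldimethylsilyl)oxy]-1-(3,4,5-trimethoxyphenyl)propan-2-yl}-1,3-dithian-2-yl)hex-5-en-2-ol F5.
- O-Methylation (NaH, MeI, THF) gives the methyl ether tert-butyl{[(1S,2R)-2-{2-[(2S)-2-methoxyhex-5-en-1-yl]-1,3-dithian-2-yl}-1-(3,4,5-trimethoxyphenyl)propoxy]}dimethylsilane F6.
- Dithiane hydrolysis (MeI, CaCO3, MeCN/H2O) returns to the route at 11.

**Step 11.** The ylide may act as a base before it olefinates. Enolisation at C5 followed by intramolecular aldol addition to the aldehyde arm would give a bridged ketol.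
Fallback: starting from 17, the keto aldehyde is avoided altogether.
- Oxidative lactonisation with TEMPO (cat.) and PhI(OAc)2 gives the γ-lactone F1.
- DIBAL-H (CH2Cl2, −78 °C) reduces it to the lactol 3a-{(1S,2S)-1-[(tert-butyldimethylsilyl)oxy]-1-(3,4,5-trimethoxyphenyl)propan-2-yl}-5-methoxyoctahydro-1-benzofuran-2-ol F7.
- Methylenetriphenylphosphorane opens the lactol to the hydroxy alkene (2R,4S)-2-allyl-2-{(1S,2S)-1-[(tert-butyldimethylsilyl)oxy]-1-(3,4,5-trimethoxyphenyl)propan-2-yl}-4-methoxycyclohexan-1-ol F8.
- Dess–Martin oxidation returns to the route at 19.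

**Step 13.** Divalent palladium may engage the terminal alkene (migration of the double bond or allylic oxidation) in competition with the enol ether.
Fallback: starting from 19, the lithium enolate (LDA, THF, −78 °C) is treated with N-tert-butylbenzenesulfinimidoyl chloride. This sulfur-based dehydrogenation gives the enone in one operation without palladium and without 20, returning to the route at 21. No new compound is made on the way.

## Further compounds

F1 | step 8 | 3a-{(1S,2S)-1-[(tert-butyldimethylsilyl)oxy]-1-(3,4,5-trimethoxyphenyl)propan-2-yl}-5-methoxyhexahydro-1-benzofuran-2(3H)-one (C3a and C5 as in 16, C7a not defined) | O=C1C[C@]2([C@H](C)[C@H](O[Si](C)(C)C(C)(C)C)c3cc(OC)c(OC)c(OC)c3)C[C@@H](OC)CCC2O1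
F2 | step 6 | 1-ethoxy-3-{(1S,2R)-1-[(tert-butyldimethylsilyl)oxy]-1-(3,4,5-trimethoxyphenyl)propan-2-yl}-5-methoxynon-8-en-1-yn-3-ol (5S, both C3 epimers) | CCOC#CC(O)(C[C@@H](OC)CCC=C)[C@H](C)[C@H](O[Si](C)(C)C(C)(C)C)c1cc(OC)c(OC)c(OC)c1
F3 | step 4 | (2R,3S)-3-[(tert-butyldimethylsilyl)oxy]-2-methyl-3-(3,4,5-trimethoxyphenyl)propanal | O=C[C@H](C)[C@H](O[Si](C)(C)C(C)(C)C)c1cc(OC)c(OC)c(OC)c1
F4 | step 4 | tert-butyl{[(1S,2R)-2-(1,3-dithian-2-yl)-1-(3,4,5-trimethoxyphenyl)propoxy]}dimethylsilane | S1CCCSC1[C@H](C)[C@H](O[Si](C)(C)C(C)(C)C)c1cc(OC)c(OC)c(OC)c1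
F5 | step 4 | (2S)-1-(2-{(1S,2R)-1-[(tert-butyldimethylsilyl)oxy]-1-(3,4,5-trimethoxyphenyl)propan-2-yl}-1,3-dithian-2-yl)hex-5-en-2-ol | C=CCC[C@H](O)CC1(SCCCS1)[C@H](C)[C@H](O[Si](C)(C)C(C)(C)C)c1cc(OC)c(OC)c(OC)c1
F6 | step 4 | tert-butyl{[(1S,2R)-2-{2-[(2S)-2-methoxyhex-5-en-1-yl]-1,3-dithian-2-yl}-1-(3,4,5-trimethoxyphenyl)propoxy]}dimethylsilane | C=CCC[C@H](OC)CC1(SCCCS1)[C@H](C)[C@H](O[Si](C)(C)C(C)(C)C)c1cc(OC)c(OC)c(OC)c1
F7 | step 11 | 3a-{(1S,2S)-1-[(tert-butyldimethylsilyl)oxy]-1-(3,4,5-trimethoxyphenyl)propan-2-yl}-5-methoxyoctahydro-1-benzofuran-2-ol (C2 and C7a not defined) | OC1C[C@]2([C@H](C)[C@H](O[Si](C)(C)C(C)(C)C)c3cc(OC)c(OC)c(OC)c3)C[C@@H](OC)CCC2O1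
F8 | step 11 | (2R,4S)-2-allyl-2-{(1S,2S)-1-[(tert-butyldimethylsilyl)oxy]-1-(3,4,5-trimethoxyphenyl)propan-2-yl}-4-methoxycyclohexan-1-ol (both C1 epimers) | C=CC[C@]1([C@H](C)[C@H](O[Si](C)(C)C(C)(C)C)c2cc(OC)c(OC)c(OC)c2)C[C@@H](OC)CCC1O
F0 | step 13 | none | none
A1 | alternative 1 | (2S,3S,3aS)-3a-allyl-5-methoxy-3-methyl-2-(3,4,5-trimethoxyphenyl)-3,3a-dihydro-1-benzofuran-6(2H)-one | C=CC[C@@]12[C@H](C)[C@@H](c3cc(OC)c(OC)c(OC)c3)OC1=CC(=O)C(OC)=C2
A2 | alternative 1 | 2-allyl-4,4,5-trimethoxycyclohexa-2,5-dien-1-one | C=CCC1=CC(OC)(OC)C(OC)=CC1=O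
A3 | alternative 1 | (E)-isoelemicin [1,2,3-trimethoxy-5-((E)-prop-1-en-1-yl)benzene] | C/C=C/c1cc(OC)c(OC)c(OC)c1
A4 | alternative 2 | 5-{(1S,2S)-1-[(tert-butyldimethylsilyl)oxy]-1-(3,4,5-trimethoxyphenyl)propan-2-yl}-4-hydroxy-3-oxo-2-oxabicyclo[2.2.2]oct-7-ene-5-carbaldehyde (endo formyl, ring configuration as in the SMILES) | O=C[C@]1([C@H](C)[C@H](O[Si](C)(C)C(C)(C)C)c3cc(OC)c(OC)c(OC)c3)C[C@H]2OC(=O)[C@]1(O)C=C2
A5 | alternative 2 | 3-hydroxy-2H-pyran-2-one | O=C1OC=CC=C1O
A6 | alternative 2 | (3S,4S)-4-[(tert-butyldimethylsilyl)oxy]-3-methyl-2-methylidene-4-(3,4,5-trimethoxyphenyl)butanal | C=C(C=O)[C@H](C)[C@H](O[Si](C)(C)C(C)(C)C)c1cc(OC)c(OC)c(OC)c1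
A7 | alternative 3 | (1S,2S)-2-[(1S,5R)-5-hydroxy-2-oxo-1-(2-oxoethyl)cyclohex-3-en-1-yl]-1-(3,4,5-trimethoxyphenyl)propyl acetate | O=CC[C@]1([C@H](C)[C@H](OC(C)=O)c2cc(OC)c(OC)c(OC)c2)C[C@@H](O)C=CC1=O
A8 | alternative 3 | (1S,2S,5Z)-6-iodo-2-methyl-4-oxo-3,3-bis(2-oxoethyl)-1-(3,4,5-trimethoxyphenyl)hex-5-en-1-yl acetate | O=CCC(CC=O)([C@H](C)[C@H](OC(C)=O)c1cc(OC)c(OC)c(OC)c1)C(=O)/C=C\I
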